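Take 4.05%: this is the hold-up h, the mean share of the charge that the amber and grey runs had been fed by 0.125 d but do not show as open intermediate or target.

| setting | amber | grey | flask |
|---|---|---|---|
| starting material | 47 mM (fed, over 4.0 h) | 47 mM (fed, over 4.0 h) | 47 mM (fed, over 4.0 h) |
| partner | 35 mM | 53 mM | 70.5 mM |
| remark | run made earlier | run made earlier |  |
| time |  |  | 15 d |

- amber (time / d: open intermediate / %, target / %): 0.125: 68.6, 2.1; 0.500: 73.5, 23.7; 2.50: 59.9, 32.3; 12.0: 43.4, 31.9
- grey (time / d: open intermediate / %, target / %): 0.125: 67.1, 4.1; 0.500: 63.6, 34.4; 2.50: 49.0, 47.0; 12.0: 37.4, 46.7

(standard deviation of a reading: 0.5 percentage points)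

1. when, up to 15 d, the flask holds most open intermediate
2. the amount of open intermediate, in percent of the starting material charged, at that time
3. the first time at which open intermediate reaches 60%, in the same percent

- the analysis behind the earlier runs scatters by 0.5 percentage points, standard deviation
- a reading or a percentage of target counts all its forms, free or not
- percentages count the whole charge, also what has not yet gone in

Now freeze h and reckon target, the other loss from open intermediate under this steady feed (semi-batch dosing). Pool the first readings: target at 0.125 d goes with partner, within scatter. Then find its time law. In the amber run target gains 0.576 d⁻¹ of the charge between 0.125 d and 0.500 d, faster than the 0.490 d⁻¹ that a rate following open intermediate alone, scaled from the small first reading, gives with the whole charge standing as open intermediate. So assume a second factor grows with time as well, which makes the rate go as t² and target as t³ during the feed.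

This gives g, the share of the charge turned to target by feed end per unit of partner, 1.67 M⁻¹. For the flask, g times 70.5 mM is 11.8%.

Bracket the peak. With h drained, the ceiling is 88.2%; with h whole, the floor is 84.2%. Expect the peak about one holding time h·t_f after feed end, near 0.173 d. Set feed minus h minus target equal to 60%, and one iteration gives 0.112 d.

The forecast, 85% at 0.175 d and 60% at 0.113 d, lies inside this bracket and says “should therefore peak just after feed end”. The flask gives 86.0% at 0.172 d and reaches 60% at 0.113 d.

    starting material → open intermediate (k = 10.0 h⁻¹)
    partner → second intermediate (k = 0.330 h⁻¹)
    open intermediate + second intermediate → target (k = 2.00 M⁻¹ h⁻¹)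
    2 open intermediate → homo product (k = 0.0290 M⁻¹ h⁻¹)
    second intermediate → side product (k = 0.0880 h⁻¹)
    crystals ⇌ target, rate k6*(cs6 - [target]) while solid is left; crystals form when [target] > cs6 (solubility = 12.0 mM, k = 27.0 h⁻¹)
    starting material ⇌ dormant form (K = 0.400, k = 0.330 h⁻¹)

Against the reckoned 11.8%, the flask holds 12.1% of target at 0.172 d. Its peak is lowered partly by the bit-by-bit addition: the same flask with the charge added at once reaches 96.7%, not 86.0%. For the neighbour flask with 18 mM of partner, g gives 3.01% of target, so its bracket runs from 92.9% to 97.0%, and that flask peaks at 95.1%.

The numbers in the tables come from a simulation from invented constants; noise was put on by code.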